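## Retrosynthetic overview

1. Feature: in the benzotropolone (C1=O, C2–H, C3–flavan A, C4–H, C4a, C5–flavan B, C6–H, C7–OH, C8–OH, C8a, C9–OH) the C9–OH/C1=O pair is the enol of a C9,C1-dione and C3=C4 is a styrene-type alkene, so a C9 ketone with C1 as dimethyl ketal and C2 as CH2 is the tropolone in masked, non-aromatic form.
2. C3=C4 is cut by ring-closing metathesis (vinyl on C4a plus the 1,1-disubstituted alkene carrying flavan A); C8a–C9 by acylation of an aryllithium with an α,α-dimethoxy ester; C1–C2 by allylation of the enolate of methyl dimethoxyacetate.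
3. Each 2,3-cis (2R,3R) chroman: O1–C2 by Mitsunobu inversion of an anti epoxy alcohol (Sharpless kinetic resolution) with 3,5-bis(benzyloxy)phenol, then C4–C4a by 6-endo epoxide–arene cyclisation.
4. Ring order: pyran ring of flavan A and pyran ring of flavan B in separate fragments, then the seven-membered ring, which becomes the tropolone on ketal hydrolysis; the benzyl ethers leave last.

Key step: step 18

Assumption: 2-bromoprop-2-enal is taken as purchasable (otherwise from acrolein by bromination and dehydrobromination), and the two flavan 3-hydroxyls are carried as benzyl ethers so that one hydrogenolysis ends the route.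

## Route

Step 1
Reactants: 1 2-bromoprop-2-enal
Product: 2 rac-2-bromopenta-1,4-dien-3-ol
Conditions: CH2=CHMgBr, THF, −78 °C; then H2O
Reagents that add atoms: vinylmagnesium bromide C=C[Mg]Br
Why: Grignard 1,2-addition to the aldehyde at −78 °C is faster than conjugate addition or bromine–magnesium exchange and gives a bis-allylic alcohol whose bromoalkene is electronically deactivated for the next step.

Step 2
Reactants: 2 rac-2-bromopenta-1,4-dien-3-ol
Product: 3 (1R)-2-bromo-1-[(2R)-oxiran-2-yl]prop-2-en-1-ol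
Conditions: Ti(O-i-Pr)4 (0.15 equiv), L-(+)-diisopropyl tartrate (0.2 equiv), t-BuOOH (0.45 equiv), 4 Å molecular sieves, CH2Cl2, −20 °C
Reagents that add atoms: tert-butyl hydroperoxide CC(C)(C)OO
Why: Sharpless kinetic resolution: with the L-(+)-tartrate the fast-reacting (R)-enantiomer is epoxidised only at its unsubstituted vinyl group (the electron-poor bromoalkene is inert) to the anti (erythro) epoxy alcohol, the tartrate fixing the oxirane carbon as R (the facial sense that gives (S)-glycidol from allyl alcohol) and the erythro preference fixing the carbinol, while stopping below half conversion should keep the product enantiopure.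

Step 3
Reactants: 3 (1R)-2-bromo-1-[(2R)-oxiran-2-yl]prop-2-en-1-ol; 4 3,5-bis(benzyloxy)phenol
Product: 5 (2R)-2-{(1S)-1-[3,5-bis(benzyloxy)phenoxy]-2-bromoprop-2-en-1-yl}oxirane
Conditions: PPh3, diisopropyl azodicarboxylate, toluene, 0 °C → rt
Reagents that add atoms: none
Why: Mitsunobu etherification: the phenol displaces the activated allylic carbinol by SN2 with inversion, turning the anti epoxy alcohol into the syn aryl ether that a 2,3-cis chroman requires, and the oxirane is untouched.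

Step 4
Reactants: 5 (2R)-2-{(1S)-1-[3,5-bis(benzyloxy)phenoxy]-2-bromoprop-2-en-1-yl}oxirane
Product: 6 (2S,3R)-5,7-bis(benzyloxy)-2-(1-bromoethenyl)-3,4-dihydro-2H-chromen-3-ol (2,3-cis)
Conditions: AuCl3 (5 mol %), AgOSO2CF3 (15 mol %), ClCH2CH2Cl, 0 °C → rt
Reagents that add atoms: none
Why: Lewis-acid intramolecular Friedel–Crafts alkylation (epoxide–arene cyclisation): the ring carbon ortho to the ether oxygen and para to a benzyloxy group attacks the terminal oxirane CH2 (6-endo), so neither stereocentre is touched and the cis relationship follows from step 3.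

Step 5
Reactants: 6 (2S,3R)-5,7-bis(benzyloxy)-2-(1-bromoethenyl)-3,4-dihydro-2H-chromen-3-ol
Product: 7 (2S,3R)-3,5,7-tris(benzyloxy)-2-(1-bromoethenyl)-3,4-dihydro-2H-chromene
Conditions: NaH, BnBr, Bu4NI (cat.), DMF, 0 °C → rt
Reagents that add atoms: benzyl bromide BrCc1ccccc1
Why: Williamson etherification of the secondary alkoxide gives a 3-O-benzyl group that survives the organometallic steps and leaves in the final hydrogenolysis.

Step 6
Reactants: 7 (2S,3R)-3,5,7-tris(benzyloxy)-2-(1-bromoethenyl)-3,4-dihydro-2H-chromene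
Product: 8 2-[(2R,3R)-3,5,7-tris(benzyloxy)-3,4-dihydro-2H-chromen-2-yl]prop-2-en-1-ol
Conditions: Bu3SnCH2OH (1.5 equiv), Pd(PPh3)4 (10 mol %), 1,4-dioxane, 90 °C
Reagents that add atoms: (tributylstannyl)methanol CCCC[Sn](CCCC)(CCCC)CO
Why: Stille coupling: oxidative addition to the alkenyl C–Br bond and transfer of the hydroxymethyl group from tin give the 2-substituted allylic alcohol, and C2 is not involved because the hindered secondary allyl aryl ether ionises far more slowly than the C–Br bond adds.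

Step 7
Reactants: 8 2-[(2R,3R)-3,5,7-tris(benzyloxy)-3,4-dihydro-2H-chromen-2-yl]prop-2-en-1-ol
Product: 9 (2R,3R)-3,5,7-tris(benzyloxy)-2-(3-bromoprop-1-en-2-yl)-3,4-dihydro-2H-chromene
Conditions: CBr4, PPh3, CH2Cl2, 0 °C
Reagents that add atoms: tetrabromomethane BrC(Br)(Br)Br
Why: Appel reaction converts the primary allylic alcohol into the bromide under neutral conditions, and because both allyl termini are CH2 the SN2 and SN2' paths give the same product.

Step 8
Reactants: 10 methyl dimethoxyacetate; 9 (2R,3R)-3,5,7-tris(benzyloxy)-2-(3-bromoprop-1-en-2-yl)-3,4-dihydro-2H-chromene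
Product: 12 methyl 2,2-dimethoxy-4-[(2R,3R)-3,5,7-tris(benzyloxy)-3,4-dihydro-2H-chromen-2-yl]pent-4-enoate, via lithium enolate of methyl dimethoxyacetate 11 (not isolated)
Conditions: LiN(i-Pr)2, THF, −78 °C; then 9, DMPU, −78 → −30 °C
Reagents that add atoms: none
Why: Ester enolate alkylation with a reactive allylic bromide forms C1–C2 and brings in C1 already as its dimethyl ketal (the enolate acts as a glyoxylate acyl-anion equivalent), the non-acidic allylic C2–H of the chroman being untouched.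

Step 9
Reactants: 13 3-bromo-4,5-dihydroxybenzaldehyde
Product: 14 3,4-bis(benzyloxy)-5-bromobenzaldehyde
Conditions: BnBr, K2CO3, DMF, 60 °C
Reagents that add atoms: benzyl bromide BrCc1ccccc1
Why: Double Williamson O-benzylation of the catechol.

Step 10
Reactants: 14 3,4-bis(benzyloxy)-5-bromobenzaldehyde
Product: 15 4,5-bis(benzyloxy)-3-bromo-2-iodobenzaldehyde
Conditions: I2, CF3CO2Ag, CH2Cl2, 0 °C → rt
Reagents that add atoms: iodine II
Why: Electrophilic aromatic iodination by CF3CO2I formed in situ should go para to the benzyloxy group that is meta to the formyl group, the site that 3,4-dialkoxybenzaldehydes take in halogenation, which places iodine between CHO and Br.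

Step 11
Reactants: 15 4,5-bis(benzyloxy)-3-bromo-2-iodobenzaldehyde
Product: 16 rac-1-[4,5-bis(benzyloxy)-3-bromo-2-iodophenyl]prop-2-en-1-ol
Conditions: CH2=CHMgBr, THF, −78 °C; then H2O
Reagents that add atoms: vinylmagnesium bromide C=C[Mg]Br
Why: Grignard 1,2-addition to the aldehyde at −78 °C, where neither aryl halide exchanges with the vinyl Grignard reagent.

Step 12
Reactants: 16 rac-1-[4,5-bis(benzyloxy)-3-bromo-2-iodophenyl]prop-2-en-1-ol
Product: 17 (S)-[4,5-bis(benzyloxy)-3-bromo-2-iodophenyl][(2R)-oxiran-2-yl]methanol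
Conditions: Ti(O-i-Pr)4 (0.15 equiv), L-(+)-diisopropyl tartrate (0.2 equiv), t-BuOOH (0.45 equiv), 4 Å molecular sieves, CH2Cl2, −20 °C
Reagents that add atoms: tert-butyl hydroperoxide CC(C)(C)OO
Why: Sharpless kinetic resolution as in step 2: the L-(+)-tartrate epoxidises the fast-reacting (R)-aryl vinyl carbinol to the anti (erythro) epoxy alcohol with the (R)-oxirane, and the reaction is stopped below half conversion.

Step 13
Reactants: 17 (S)-[4,5-bis(benzyloxy)-3-bromo-2-iodophenyl][(2R)-oxiran-2-yl]methanol; 4 3,5-bis(benzyloxy)phenol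
Product: 18 (2R)-2-{(R)-[4,5-bis(benzyloxy)-3-bromo-2-iodophenyl][3,5-bis(benzyloxy)phenoxy]methyl}oxirane
Conditions: PPh3, diisopropyl azodicarboxylate, toluene, 0 °C → rt
Reagents that add atoms: none
Why: Mitsunobu etherification with SN2 inversion at the benzylic carbinol (the bromo and iodo substituents disfavour ionisation) gives the syn aryl ether and thereby sets C2 of flavan B as R.

Step 14
Reactants: 18 (2R)-2-{(R)-[4,5-bis(benzyloxy)-3-bromo-2-iodophenyl][3,5-bis(benzyloxy)phenoxy]methyl}oxirane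
Product: 19 (2R,3R)-5,7-bis(benzyloxy)-2-[4,5-bis(benzyloxy)-3-bromo-2-iodophenyl]-3,4-dihydro-2H-chromen-3-ol
Conditions: AuCl3 (5 mol %), AgOSO2CF3 (15 mol %), ClCH2CH2Cl, 0 °C → rt
Reagents that add atoms: none
Why: The same Lewis-acid 6-endo epoxide–arene Friedel–Crafts cyclisation as in step 4 closes the pyran ring at the terminal oxirane carbon and gives the 2,3-cis chromanol with both aryl halides untouched.

Step 15
Reactants: 19 (2R,3R)-5,7-bis(benzyloxy)-2-[4,5-bis(benzyloxy)-3-bromo-2-iodophenyl]-3,4-dihydro-2H-chromen-3-ol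
Product: 20 (2R,3R)-3,5,7-tris(benzyloxy)-2-[4,5-bis(benzyloxy)-3-bromo-2-iodophenyl]-3,4-dihydro-2H-chromene
Conditions: NaH, BnBr, Bu4NI (cat.), DMF, 0 °C → rt
Reagents that add atoms: benzyl bromide BrCc1ccccc1
Why: Williamson etherification of the secondary alkoxide, with no epimerisable centre because all phenols are protected.

Step 16
Reactants: 20 (2R,3R)-3,5,7-tris(benzyloxy)-2-[4,5-bis(benzyloxy)-3-bromo-2-iodophenyl]-3,4-dihydro-2H-chromene
Product: 21 (2R,3R)-3,5,7-tris(benzyloxy)-2-[4,5-bis(benzyloxy)-3-bromo-2-ethenylphenyl]-3,4-dihydro-2H-chromene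
Conditions: tributyl(vinyl)stannane (1.2 equiv), Pd(PPh3)4 (5 mol %), CuI (10 mol %), DMF, 60 °C
Reagents that add atoms: tributyl(vinyl)stannane C=C[Sn](CCCC)(CCCC)CCCC
Why: Stille coupling chemoselective for the aryl C–I bond over the neighbouring C–Br bond installs the C4a vinyl group only after the Lewis-acid steps, which an electron-rich styrene would not be expected to survive.

Step 17
Reactants: 21 (2R,3R)-3,5,7-tris(benzyloxy)-2-[4,5-bis(benzyloxy)-3-bromo-2-ethenylphenyl]-3,4-dihydro-2H-chromene; 12 methyl 2,2-dimethoxy-4-[(2R,3R)-3,5,7-tris(benzyloxy)-3,4-dihydro-2H-chromen-2-yl]pent-4-enoate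
Product: 23 1-{2,3-bis(benzyloxy)-6-ethenyl-5-[(2R,3R)-3,5,7-tris(benzyloxy)-3,4-dihydro-2H-chromen-2-yl]phenyl}-2,2-dimethoxy-4-[(2R,3R)-3,5,7-tris(benzyloxy)-3,4-dihydro-2H-chromen-2-yl]pent-4-en-1-one, via aryllithium 22 (not isolated)
Conditions: n-BuLi (1.05 equiv), THF, −78 °C, 10 min; then 12, −78 → −40 °C; then H2O
Reagents that add atoms: none
Why: Bromine–lithium exchange and acylation of the aryllithium by the α,α-dimethoxy ester form C8a–C9, the methoxy-chelated lithium hemiketal persisting until work-up and the resulting ketone being too hindered (quaternary α-carbon, 2,6-disubstituted aryl) for a second addition.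

Step 18
Reactants: 23 1-{2,3-bis(benzyloxy)-6-ethenyl-5-[(2R,3R)-3,5,7-tris(benzyloxy)-3,4-dihydro-2H-chromen-2-yl]phenyl}-2,2-dimethoxy-4-[(2R,3R)-3,5,7-tris(benzyloxy)-3,4-dihydro-2H-chromen-2-yl]pent-4-en-1-one
Product: 24 3,4-bis(benzyloxy)-6,6-dimethoxy-1,8-bis[(2R,3R)-3,5,7-tris(benzyloxy)-3,4-dihydro-2H-chromen-2-yl]-6,7-dihydro-5H-benzo[7]annulen-5-one (C9 ketone, C1 dimethyl ketal, C3=C4 alkene in the numbering of the overview)
Conditions: (H2IMes)Cl2Ru(=CH-C6H4-2-O-i-Pr) (second-generation Hoveyda–Grubbs catalyst, 10 mol % in two portions), 1,4-benzoquinone (20 mol %), toluene (0.002 M), 80 °C, argon sparge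
Reagents that add atoms: none
Why: Olefin metathesis by the metallacyclobutane mechanism: after loss of the isopropoxystyrene ligand the ruthenium carbene loads on the monosubstituted aryl vinyl group, and the ruthenium benzylidene so formed adds across the 1,1-disubstituted alkene to a ruthenacyclobutane that cycloreverts to the C3=C4 bond and Ru=CH2, ethene being lost. The closest known reaction type is ring-closing metathesis of ortho-vinyl aryl ketones to benzocycloheptenones with a trisubstituted styrenyl double bond. The one ring formed is seven-membered and closes between two ortho-disposed chains, the ring size allowing only the cis ring alkene. No stereocentre is created, and the four existing ones lie away from any acidic or ionising site under these neutral conditions. The selectivity needed is ring closure over dimerisation and over migration of the 1,1-disubstituted double bond towards the C2 ether of flavan A; the ortho arrangement, the ketone and gem-dimethoxy carbon in the tether, high dilution and benzoquinone as a scavenger of ruthenium hydrides should secure it. Ketone, ketal, benzyl ethers and chroman oxygens are inert to the catalyst.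

Step 19
Reactants: 24 3,4-bis(benzyloxy)-6,6-dimethoxy-1,8-bis[(2R,3R)-3,5,7-tris(benzyloxy)-3,4-dihydro-2H-chromen-2-yl]-6,7-dihydro-5H-benzo[7]annulen-5-one
Product: 26 octa-O-benzyltheaflavin (3,4-bis(benzyloxy)-6-hydroxy-1,8-bis[(2R,3R)-3,5,7-tris(benzyloxy)-3,4-dihydro-2H-chromen-2-yl]-5H-benzo[7]annulen-5-one, the benzotropolone), via 5,6-dione 25 (not isolated)
Conditions: 1 M aq. HCl/THF (1:4), 50 °C
Reagents that add atoms: water O
Why: Acid-catalysed hydrolysis of the C1 dimethyl ketal gives the C9,C1-dione, which enolises from C2 at once because the resulting benzotropolone is aromatic, while benzyl ethers and chroman rings tolerate the dilute acid.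

Step 20
Reactants: 26 octa-O-benzyltheaflavin
Product: 27 theaflavin
Conditions: H2 (1 atm), Pd(OH)2 on carbon, THF/MeOH (1:1), rt; filtration under argon
Reagents that add atoms: none
Why: Hydrogenolysis of the eight benzyl ethers (six aryl, two secondary alkyl) under mild conditions that leave the aromatic tropolone and the chroman C2–O bonds intact.

## Compound list

1 | 2-bromoprop-2-enal | C=C(Br)C=O | starting material
2 | rac-2-bromopenta-1,4-dien-3-ol | C=CC(O)C(Br)=C | intermediate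
3 | (1R)-2-bromo-1-[(2R)-oxiran-2-yl]prop-2-en-1-ol | C=C(Br)[C@H](O)[C@H]1CO1 | intermediate
4 | 3,5-bis(benzyloxy)phenol | Oc1cc(OCc2ccccc2)cc(OCc2ccccc2)c1 | starting material
5 | (2R)-2-{(1S)-1-[3,5-bis(benzyloxy)phenoxy]-2-bromoprop-2-en-1-yl}oxirane | C=C(Br)[C@@H](Oc1cc(OCc9ccccc9)cc(OCc9ccccc9)c1)[C@H]2CO2 | intermediate
6 | (2S,3R)-5,7-bis(benzyloxy)-2-(1-bromoethenyl)-3,4-dihydro-2H-chromen-3-ol | C=C(Br)[C@H]1Oc2cc(OCc9ccccc9)cc(OCc9ccccc9)c2C[C@H]1O | intermediate
7 | (2S,3R)-3,5,7-tris(benzyloxy)-2-(1-bromoethenyl)-3,4-dihydro-2H-chromene | C=C(Br)[C@H]1Oc2cc(OCc9ccccc9)cc(OCc9ccccc9)c2C[C@H]1OCc9ccccc9 | intermediate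
8 | 2-[(2R,3R)-3,5,7-tris(benzyloxy)-3,4-dihydro-2H-chromen-2-yl]prop-2-en-1-ol | OCC(=C)[C@H]1Oc2cc(OCc9ccccc9)cc(OCc9ccccc9)c2C[C@H]1OCc9ccccc9 | intermediate
9 | (2R,3R)-3,5,7-tris(benzyloxy)-2-(3-bromoprop-1-en-2-yl)-3,4-dihydro-2H-chromene | BrCC(=C)[C@H]1Oc2cc(OCc9ccccc9)cc(OCc9ccccc9)c2C[C@H]1OCc9ccccc9 | intermediate
10 | methyl dimethoxyacetate | COC(OC)C(=O)OC | starting material
11 | lithium enolate of methyl dimethoxyacetate (lithium 1,2,2-trimethoxyethenolate) | [Li]OC(OC)=C(OC)OC | intermediate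
12 | methyl 2,2-dimethoxy-4-[(2R,3R)-3,5,7-tris(benzyloxy)-3,4-dihydro-2H-chromen-2-yl]pent-4-enoate | COC(=O)C(OC)(OC)CC(=C)[C@H]1Oc2cc(OCc9ccccc9)cc(OCc9ccccc9)c2C[C@H]1OCc9ccccc9 | intermediate
13 | 3-bromo-4,5-dihydroxybenzaldehyde | O=Cc1cc(O)c(O)c(Br)c1 | starting material
14 | 3,4-bis(benzyloxy)-5-bromobenzaldehyde | O=Cc1cc(OCc9ccccc9)c(OCc9ccccc9)c(Br)c1 | intermediate
15 | 4,5-bis(benzyloxy)-3-bromo-2-iodobenzaldehyde | O=Cc1cc(OCc9ccccc9)c(OCc9ccccc9)c(Br)c1I | intermediate
16 | rac-1-[4,5-bis(benzyloxy)-3-bromo-2-iodophenyl]prop-2-en-1-ol | C=CC(O)c1cc(OCc9ccccc9)c(OCc9ccccc9)c(Br)c1I | intermediate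
17 | (S)-[4,5-bis(benzyloxy)-3-bromo-2-iodophenyl][(2R)-oxiran-2-yl]methanol | Ic1c(Br)c(OCc9ccccc9)c(OCc9ccccc9)cc1[C@H](O)[C@H]2CO2 | intermediate
18 | (2R)-2-{(R)-[4,5-bis(benzyloxy)-3-bromo-2-iodophenyl][3,5-bis(benzyloxy)phenoxy]methyl}oxirane | Ic1c(Br)c(OCc9ccccc9)c(OCc9ccccc9)cc1[C@@H](Oc3cc(OCc9ccccc9)cc(OCc9ccccc9)c3)[C@H]2CO2 | intermediate
19 | (2R,3R)-5,7-bis(benzyloxy)-2-[4,5-bis(benzyloxy)-3-bromo-2-iodophenyl]-3,4-dihydro-2H-chromen-3-ol | Ic1c(Br)c(OCc9ccccc9)c(OCc9ccccc9)cc1[C@H]2Oc3cc(OCc9ccccc9)cc(OCc9ccccc9)c3C[C@H]2O | intermediate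
20 | (2R,3R)-3,5,7-tris(benzyloxy)-2-[4,5-bis(benzyloxy)-3-bromo-2-iodophenyl]-3,4-dihydro-2H-chromene | Ic1c(Br)c(OCc9ccccc9)c(OCc9ccccc9)cc1[C@H]2Oc3cc(OCc9ccccc9)cc(OCc9ccccc9)c3C[C@H]2OCc9ccccc9 | intermediate
21 | (2R,3R)-3,5,7-tris(benzyloxy)-2-[4,5-bis(benzyloxy)-3-bromo-2-ethenylphenyl]-3,4-dihydro-2H-chromene | C=Cc1c(Br)c(OCc9ccccc9)c(OCc9ccccc9)cc1[C@H]2Oc3cc(OCc9ccccc9)cc(OCc9ccccc9)c3C[C@H]2OCc9ccccc9 | intermediate
22 | {2,3-bis(benzyloxy)-6-ethenyl-5-[(2R,3R)-3,5,7-tris(benzyloxy)-3,4-dihydro-2H-chromen-2-yl]phenyl}lithium | [Li]c1c(C=C)c([C@H]2Oc3cc(OCc9ccccc9)cc(OCc9ccccc9)c3C[C@H]2OCc9ccccc9)cc(OCc9ccccc9)c1OCc9ccccc9 | intermediate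
23 | 1-{2,3-bis(benzyloxy)-6-ethenyl-5-[(2R,3R)-3,5,7-tris(benzyloxy)-3,4-dihydro-2H-chromen-2-yl]phenyl}-2,2-dimethoxy-4-[(2R,3R)-3,5,7-tris(benzyloxy)-3,4-dihydro-2H-chromen-2-yl]pent-4-en-1-one | C=Cc1c([C@H]5Oc6cc(OCc9ccccc9)cc(OCc9ccccc9)c6C[C@H]5OCc9ccccc9)cc(OCc9ccccc9)c(OCc9ccccc9)c1C(=O)C(OC)(OC)CC(=C)[C@H]3Oc4cc(OCc9ccccc9)cc(OCc9ccccc9)c4C[C@H]3OCc9ccccc9 | intermediate
24 | 3,4-bis(benzyloxy)-6,6-dimethoxy-1,8-bis[(2R,3R)-3,5,7-tris(benzyloxy)-3,4-dihydro-2H-chromen-2-yl]-6,7-dihydro-5H-benzo[7]annulen-5-one | O=C1C(OC)(OC)CC([C@H]3Oc4cc(OCc9ccccc9)cc(OCc9ccccc9)c4C[C@H]3OCc9ccccc9)=Cc2c([C@H]5Oc6cc(OCc9ccccc9)cc(OCc9ccccc9)c6C[C@H]5OCc9ccccc9)cc(OCc9ccccc9)c(OCc9ccccc9)c21 | intermediate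
25 | 3,4-bis(benzyloxy)-1,8-bis[(2R,3R)-3,5,7-tris(benzyloxy)-3,4-dihydro-2H-chromen-2-yl]-5H-benzo[7]annulene-5,6(7H)-dione | O=C1C(=O)CC([C@H]3Oc4cc(OCc9ccccc9)cc(OCc9ccccc9)c4C[C@H]3OCc9ccccc9)=Cc2c([C@H]5Oc6cc(OCc9ccccc9)cc(OCc9ccccc9)c6C[C@H]5OCc9ccccc9)cc(OCc9ccccc9)c(OCc9ccccc9)c21 | intermediate
26 | octa-O-benzyltheaflavin (benzotropolone with free C9–OH) | O=c1cc([C@H]2Oc3cc(OCc9ccccc9)cc(OCc9ccccc9)c3C[C@H]2OCc9ccccc9)cc2c([C@H]3Oc4cc(OCc9ccccc9)cc(OCc9ccccc9)c4C[C@H]3OCc9ccccc9)cc(OCc9ccccc9)c(OCc9ccccc9)c2c1O | intermediate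
27 | theaflavin | O=c1cc([C@H]2Oc3cc(O)cc(O)c3C[C@H]2O)cc2c([C@H]3Oc4cc(O)cc(O)c4C[C@H]3O)cc(O)c(O)c2c1O | target

## Step count and risks

Total steps: 20. Longest linear sequence: 12 steps (steps 1–8 or steps 9–16, then steps 17–20).

Steps most likely to fail:

Step 18 (ring-closing metathesis). What may go wrong: ruthenium loads slowly on a vinyl group flanked by two ortho substituents, so catalyst decay, intermolecular metathesis and migration of the 1,1-disubstituted double bond towards the C2 ether outrun ring closure. Fallback, a relay ring-closing metathesis that forms the same C3=C4 bond: setting out from 20, Stille coupling with (E)-tributyl[3-(prop-2-en-1-yloxy)prop-1-en-1-yl]stannane (Pd(PPh3)4, CuI, DMF, 60 °C) should give the relay bromide (2R,3R)-3,5,7-tris(benzyloxy)-2-{4,5-bis(benzyloxy)-3-bromo-2-[(1E)-3-(prop-2-en-1-yloxy)prop-1-en-1-yl]phenyl}-3,4-dihydro-2H-chromene F1. Bromine–lithium exchange (n-BuLi, THF, −78 °C) and acylation with ester 12 should then give the relay ketone 1-{2,3-bis(benzyloxy)-6-[(1E)-3-(prop-2-en-1-yloxy)prop-1-en-1-yl]-5-[(2R,3R)-3,5,7-tris(benzyloxy)-3,4-dihydro-2H-chromen-2-yl]phenyl}-2,2-dimethoxy-4-[(2R,3R)-3,5,7-tris(benzyloxy)-3,4-dihydro-2H-chromen-2-yl]pent-4-en-1-one F2. With the same catalyst the carbene loads on the unhindered terminal allyl ether, closes to 2,5-dihydrofuran and is thereby delivered to the benzylic carbon, from which it closes onto the 1,1-disubstituted alkene; the route is rejoined at 24.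

Step 10 (iodination). What may go wrong: substitution at the crowded site between CHO and Br is slow and reversible (protodeiodination), and forcing it begins to cleave or iodinate the benzyl ethers. Fallback, nitration followed by a Sandmeyer reaction: setting out from 14, HNO3 in AcOH at 10 °C should nitrate irreversibly at the same site para to the benzyloxy group to give 4,5-bis(benzyloxy)-3-bromo-2-nitrobenzaldehyde F3. Fe, aq. HCl, EtOH, 60 °C should reduce it to 2-amino-4,5-bis(benzyloxy)-3-bromobenzaldehyde F4, which is diazotised at once (NaNO2, aq. HCl, MeCN, 0 °C) and treated with KI; the route is rejoined at 15.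

Step 6 (hydroxymethylation). What may go wrong: the hydroxymethyl group transfers from tin too slowly, so butyl transfer and protodebromination compete and prolonged heating lets zerovalent palladium ionise the allyl aryl ether with loss of configuration at C2. Fallback, carbonylation then reduction: setting out from 7, Pd(OAc)2 with Ph2P(CH2)3PPh2, CO (1 atm), MeOH, i-Pr2NEt, DMF, 60 °C should give methyl 2-[(2R,3R)-3,5,7-tris(benzyloxy)-3,4-dihydro-2H-chromen-2-yl]prop-2-enoate F5 through fast CO insertion into the alkenyl–palladium bond. i-Bu2AlH (CH2Cl2, −78 °C) should reduce the ester to the allylic alcohol; the route is rejoined at 8.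

## Further compounds

F1 | step 18 | (2R,3R)-3,5,7-tris(benzyloxy)-2-{4,5-bis(benzyloxy)-3-bromo-2-[(1E)-3-(prop-2-en-1-yloxy)prop-1-en-1-yl]phenyl}-3,4-dihydro-2H-chromene | C=CCOC/C=C/c1c(Br)c(OCc9ccccc9)c(OCc9ccccc9)cc1[C@H]2Oc3cc(OCc9ccccc9)cc(OCc9ccccc9)c3C[C@H]2OCc9ccccc9
F2 | step 18 | 1-{2,3-bis(benzyloxy)-6-[(1E)-3-(prop-2-en-1-yloxy)prop-1-en-1-yl]-5-[(2R,3R)-3,5,7-tris(benzyloxy)-3,4-dihydro-2H-chromen-2-yl]phenyl}-2,2-dimethoxy-4-[(2R,3R)-3,5,7-tris(benzyloxy)-3,4-dihydro-2H-chromen-2-yl]pent-4-en-1-one | C=CCOC/C=C/c1c([C@H]5Oc6cc(OCc9ccccc9)cc(OCc9ccccc9)c6C[C@H]5OCc9ccccc9)cc(OCc9ccccc9)c(OCc9ccccc9)c1C(=O)C(OC)(OC)CC(=C)[C@H]3Oc4cc(OCc9ccccc9)cc(OCc9ccccc9)c4C[C@H]3OCc9ccccc9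
F3 | step 10 | 4,5-bis(benzyloxy)-3-bromo-2-nitrobenzaldehyde | O=Cc1cc(OCc9ccccc9)c(OCc9ccccc9)c(Br)c1[N+](=O)[O-]
F4 | step 10 | 2-amino-4,5-bis(benzyloxy)-3-bromobenzaldehyde | O=Cc1cc(OCc9ccccc9)c(OCc9ccccc9)c(Br)c1N
F5 | step 6 | methyl 2-[(2R,3R)-3,5,7-tris(benzyloxy)-3,4-dihydro-2H-chromen-2-yl]prop-2-enoate | COC(=O)C(=C)[C@H]1Oc2cc(OCc9ccccc9)cc(OCc9ccccc9)c2C[C@H]1OCc9ccccc9
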